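**Plan**

- Retrosynthesis: cut (a) the bond between ring carbon C5 and the benzylic carbon C1' into two electrophiles, an aryl bromide and a primary alkyl bromide; (b) the C7'–C8' bond by acetylide alkylation, the C8'=C9' olefin staying an alkyne until late; (c) the C13'–C14' bond by epoxide alkynylation, after which the triple bond is walked to the chain end.
- Forward: (S)-2-ethyloxirane plus hexynyllithium, alkyne zipper, alkylation with 1,7-dibromoheptane, Lindlar reduction, nickel-catalysed reductive coupling with silylated 5-bromoresorcinol, desilylation. The only ring, the benzene ring, is bought intact.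
- Stereochemistry: C15' (S) comes from the purchased epoxide, which is opened at its CH2 carbon so the stereocentre is never touched. The 8'Z olefin comes from syn semi-hydrogenation of the alkyne.
- Enabling feature: ring carbon C5 is meta to both oxygens, so it is out of reach of electrophilic substitution or ortho-metalation but available as a C–Br electrophile. C1' is an unbranched primary carbon, seven CH2 groups from the C8'=C9' olefin and fourteen bonds from C15'. A C1' radical can therefore be made and captured by nickel without cyclizing, moving the olefin or disturbing the free carbinol, so two carbons of like (electrophilic) polarity are joined reductively with no organometallic reagent to prepare.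

Key step: step 6

Remark: the side chain is numbered C1' (benzylic) to C17'; compounds 1, 2, 7 and 11 are taken to be catalogue materials.

**Route**

Step 1
Reactants: 1 (2S)-2-ethyloxirane; 2 hex-1-yne
Product: 4 (3S)-dec-5-yn-3-ol, via lithium hex-1-yn-1-ide 3 (not isolated)
Conditions: n-BuLi, THF, −78 °C; BF3·OEt2, −78 °C; then 1, −78 °C; H2O
Reagents that add atoms: none
Why: Yamaguchi–Hirao alkynylation, in which the BF3-activated terminal epoxide is opened by the lithium acetylide in an SN2 reaction at the unsubstituted CH2 carbon, so the C–O stereocentre of 1 is untouched and becomes the (S)-carbinol that is C15' of the target.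

Step 2
Reactants: 4 (3S)-dec-5-yn-3-ol
Product: 6 (3S)-dec-9-yn-3-ol, via dipotassium alkoxide-acetylide of (3S)-dec-9-yn-3-ol 5 (not isolated)
Conditions: KH (4.5 equiv), H2N(CH2)3NH2, rt; then 4, 0 °C to rt; H2O
Reagents that add atoms: none
Why: Alkyne zipper reaction, in which potassium 3-aminopropylamide moves the triple bond by propargyl/allenyl proton shifts along the unbranched chain away from the alkoxide (which blocks passage through C3) until it is trapped irreversibly as the terminal acetylide; the carbinol carbon carries no acidic hydrogen, so its configuration should be retained.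

Step 3
Reactants: 6 (3S)-dec-9-yn-3-ol; 7 1,7-dibromoheptane
Product: 9 (3S)-17-bromoheptadec-9-yn-3-ol, via dilithium alkoxide-acetylide of (3S)-dec-9-yn-3-ol 8 (not isolated)
Conditions: n-BuLi (2.1 equiv), THF/DMPU, −40 to 0 °C; then 7 (4 equiv), 0 °C to rt; H2O
Reagents that add atoms: none
Why: Acetylide alkylation (SN2), in which the carbon end of the O,C-dianion is far more nucleophilic toward a primary bromide than the lithium alkoxide, while the excess of the symmetrical dibromide suppresses double alkylation.

Step 4
Reactants: 9 (3S)-17-bromoheptadec-9-yn-3-ol
Product: 10 (3S,9Z)-17-bromoheptadec-9-en-3-ol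
Conditions: H2 (1 atm), Lindlar catalyst (Pd on CaCO3 poisoned with Pb(OAc)2), quinoline, EtOAc, rt
Reagents that add atoms: none
Why: Lindlar semi-hydrogenation, in which syn delivery of hydrogen on the poisoned palladium surface sets the olefin as Z and the deactivated catalyst should leave the primary C–Br bond and the product alkene alone.

Step 5
Reactants: 11 5-bromobenzene-1,3-diol
Product: 12 [(5-bromo-1,3-phenylene)bis(oxy)]bis(tert-butyldimethylsilane)
Conditions: TBSCl (2.4 equiv), imidazole, DMF, rt
Reagents that add atoms: tert-butyldimethylsilyl chloride (TBSCl), CC(C)(C)[Si](C)(C)Cl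
Why: Imidazole-promoted silylation of phenols, which masks the two acidic hydroxyls for the coupling with groups that fluoride removes in the last step.

Step 6
Reactants: 10 (3S,9Z)-17-bromoheptadec-9-en-3-ol; 12 [(5-bromo-1,3-phenylene)bis(oxy)]bis(tert-butyldimethylsilane)
Product: 13 (3S,9Z)-17-{3,5-bis[(tert-butyldimethylsilyl)oxy]phenyl}heptadec-9-en-3-ol
Conditions: NiBr2·MeOCH2CH2OMe (10 mol%), 4,4'-di-tert-butyl-2,2'-bipyridine (10 mol%), NaI (25 mol%), pyridine (10 mol%), Zn dust (2 equiv), 10 (1.2 equiv), DMPU, 60 °C
Reagents that add atoms: none
Why: Nickel-catalysed reductive cross-electrophile coupling (closest known type: the nickel/bipyridine/zinc coupling of aryl bromides with primary alkyl bromides), in which bipyridine-ligated zerovalent nickel adds oxidatively to the C5–Br bond of 12, the resulting divalent arylnickel bromide captures the primary C1' radical that a monovalent nickel halide generates from 10 by halogen abstraction (assisted by bromide/iodide exchange), and the trivalent aryl(alkyl)nickel species reductively eliminates the C5–C1' bond before zinc returns nickel to the zerovalent state. No ring is closed and no stereocentre is formed. Cross-selectivity over biaryl or bialkyl formation rests on the two electrophiles being activated by different mechanisms, two-electron oxidative addition for the sp2 bromide and halogen abstraction to a radical for the sp3 bromide. The substrate secures chemoselectivity: the C1' radical is seven methylenes from the C8'=C9' olefin, so 8-exo or 9-endo cyclization cannot compete with capture by nickel, the primary alkylnickel has no driving force for chain walking so the position and Z geometry of the olefin should persist, and since no basic organometallic is formed the free C15' hydroxyl needs no protection and its distant stereocentre is untouched. Partial loss of an aryl silyl group would be harmless because both are removed in the next step.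

Step 7
Reactants: 13 (3S,9Z)-17-{3,5-bis[(tert-butyldimethylsilyl)oxy]phenyl}heptadec-9-en-3-ol
Product: 14 Hansfordiol G, 5-[(8Z,15S)-15-hydroxyheptadec-8-en-1-yl]benzene-1,3-diol
Conditions: KHF2 (2.5 equiv), MeOH/THF, rt
Reagents that add atoms: none
Why: Fluoride-mediated desilylation, in which fluoride attacks silicon and releases the phenols at room temperature under conditions to which the Z-olefin, the secondary alcohol and its stereocentre are inert.

**Compound list**

1 | (2S)-2-ethyloxirane [(S)-1,2-epoxybutane] | CC[C@H]1CO1 | starting material
2 | hex-1-yne | CCCCC#C | starting material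
3 | lithium hex-1-yn-1-ide | [Li]C#CCCCC | intermediate
4 | (3S)-dec-5-yn-3-ol | CC[C@H](O)CC#CCCCC | intermediate
5 | dipotassium alkoxide-acetylide of (3S)-dec-9-yn-3-ol | CC[C@H](O[K])CCCCCC#C[K] | intermediate
6 | (3S)-dec-9-yn-3-ol | CC[C@H](O)CCCCCC#C | intermediate
7 | 1,7-dibromoheptane | BrCCCCCCCBr | starting material
8 | dilithium alkoxide-acetylide of (3S)-dec-9-yn-3-ol | CC[C@H](O[Li])CCCCCC#C[Li] | intermediate
9 | (3S)-17-bromoheptadec-9-yn-3-ol | CC[C@H](O)CCCCCC#CCCCCCCCBr | intermediate
10 | (3S,9Z)-17-bromoheptadec-9-en-3-ol | CC[C@H](O)CCCCC/C=C\CCCCCCCBr | intermediate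
11 | 5-bromobenzene-1,3-diol | Oc1cc(Br)cc(O)c1 | starting material
12 | [(5-bromo-1,3-phenylene)bis(oxy)]bis(tert-butyldimethylsilane) | CC(C)(C)[Si](C)(C)Oc1cc(Br)cc(O[Si](C)(C)C(C)(C)C)c1 | intermediate
13 | (3S,9Z)-17-{3,5-bis[(tert-butyldimethylsilyl)oxy]phenyl}heptadec-9-en-3-ol | CC[C@H](O)CCCCC/C=C\CCCCCCCc1cc(O[Si](C)(C)C(C)(C)C)cc(O[Si](C)(C)C(C)(C)C)c1 | intermediate
14 | Hansfordiol G, 5-[(8Z,15S)-15-hydroxyheptadec-8-en-1-yl]benzene-1,3-diol | CC[C@H](O)CCCCC/C=C\CCCCCCCc1cc(O)cc(O)c1 | target

**Step count and risks**

Total step count: 7. Longest linear sequence: 6 (steps 1, 2, 3, 4, 6, 7); step 5 is the one-step side branch.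

Steps most likely to fail:

1. Step 6. The reductive coupling may be eroded by homocoupling of either bromide, by reduction of the C–Br bonds, or by nickel hydride-mediated migration of the olefin. Fallback: the same bond would be made with conventional polarity by a copper-catalysed Kumada–Corriu-type alkylation. Setting out from 12, magnesium insertion (Mg turnings, LiCl, THF) should give [3,5-bis(tert-butyldimethylsilyloxy)phenyl]magnesium bromide F1. About 2.2 equivalents of it would be added to 10 with catalytic Li2CuCl4 in THF/NMP at 0 °C. The first equivalent converts the hydroxyl into the bromomagnesium alkoxide of 10 F2, and the second displaces the primary bromide through an aryl cuprate in an SN2 process that leaves the olefin alone. Aqueous work-up rejoins the route at 13.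

2. Step 2. The zipper may stall before the chain end, or the prolonged exposure to the amide base may degrade the alkoxide or erode its enantiopurity. Fallback: the terminal alkyne would be brought in ready-made instead of being walked into place, setting out from 1 and replacing steps 1 and 2. Purchased 6-chlorohex-1-yne F3 would be deprotonated (n-BuLi, THF, −78 °C) to lithium 6-chlorohex-1-yn-1-ide F4 and silylated with Me3SiCl to (6-chlorohex-1-yn-1-yl)trimethylsilane F5. Magnesium (THF, reflux) should then give [6-(trimethylsilyl)hex-5-yn-1-yl]magnesium chloride F6, which would open 1 at its CH2 carbon under CuI catalysis (THF, −30 °C) to (3S)-10-(trimethylsilyl)dec-9-yn-3-ol F7. Catalytic K2CO3 in MeOH would remove the silyl group and rejoin the route at 6.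

3. Step 3. Competing O-alkylation of the alkoxide, double alkylation of the dibromide or E2 elimination may lower the efficiency of the dianion alkylation. Fallback: instead of relying on the kinetic preference for C-alkylation, the carbinol would be masked, setting out from 6. Silylation (TBSCl, imidazole, DMF) should give tert-butyl{[(3S)-dec-9-yn-3-yl]oxy}dimethylsilane F8. One equivalent of n-BuLi (THF/DMPU, −40 °C) would form the lithium acetylide of the silyl ether F9, which would be alkylated with excess 7 to tert-butyl{[(3S)-17-bromoheptadec-9-yn-3-yl]oxy}dimethylsilane F10. Catalytic HCl in MeOH would cleave the alkyl silyl ether and rejoin the route at 9.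

**Further compounds**

F1 | step 6 | [3,5-bis(tert-butyldimethylsilyloxy)phenyl]magnesium bromide | CC(C)(C)[Si](C)(C)Oc1cc([Mg]Br)cc(O[Si](C)(C)C(C)(C)C)c1
F2 | step 6 | bromomagnesium alkoxide of 10 | CC[C@H](O[Mg]Br)CCCCC/C=C\CCCCCCCBr
F3 | step 2 | 6-chlorohex-1-yne | ClCCCCC#C
F4 | step 2 | lithium 6-chlorohex-1-yn-1-ide | [Li]C#CCCCCCl
F5 | step 2 | (6-chlorohex-1-yn-1-yl)trimethylsilane | C[Si](C)(C)C#CCCCCCl
F6 | step 2 | [6-(trimethylsilyl)hex-5-yn-1-yl]magnesium chloride | C[Si](C)(C)C#CCCCC[Mg]Cl
F7 | step 2 | (3S)-10-(trimethylsilyl)dec-9-yn-3-ol | CC[C@H](O)CCCCCC#C[Si](C)(C)C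
F8 | step 3 | tert-butyl{[(3S)-dec-9-yn-3-yl]oxy}dimethylsilane | CC[C@H](O[Si](C)(C)C(C)(C)C)CCCCCC#C
F9 | step 3 | lithium acetylide of the silyl ether | CC[C@H](O[Si](C)(C)C(C)(C)C)CCCCCC#C[Li]
F10 | step 3 | tert-butyl{[(3S)-17-bromoheptadec-9-yn-3-yl]oxy}dimethylsilane | CC[C@H](O[Si](C)(C)C(C)(C)C)CCCCCC#CCCCCCCCBr
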